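At the start of Wednesday's flask Z goes to L more slowly than to X, at 0.25 of that rate, and two chemists who accept this disagree over what follows.

the same everywhere: Z 0.29 M; X 0.0580 M; time 2.0 min

| flask | L |
|---|---|
| Sunday's | 0.260 M |
| Wednesday's | 0.340 M |

    Z + L → E + Q (k1 = 0.179 /M/s)
    L + E ⇌ L.E, settled at all times (K2 = 22200 /M)
    Z + E → Z.E (k3 = 0.136 /M/s)
    Z + X → Z.X (k4 = 4.23 /M/s)

* part of the Z that has reacted at the end, Sunday's
* part of the Z that has reacted at the end, Wednesday's
* what raising the concentration of L from its lowest to its highest value here does to the part of the Z that has reacted (changes below 5 percentage points count as none) (it rises / no change / it falls)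

The first chemist counts one L per Z. In Sunday's flask, X and L together come to 0.318 M, more than the 0.29 M of Z, and the run lasts 8.06 half-lives of Z by the step to Q. That view expects 100 percent on both days, so no change.

The second chemist watches E. At the start of Sunday's flask, the equilibrium constant times L is 5800, so L.E is favoured over free E by that factor, and each E formed takes a second L out of play.

My own reckoning follows the second view. Counted double, L is the limiting reagent, because half its charge is less than the Z that X leaves. Sunday's flask gives 64.8%, which I name the two-L mark, the part of the charged Z reacted once X has taken its own charge of Z and each further Z has cost two L. Wednesday's flask gives 78.6%. The equilibrium constant times L shrinks as free L falls, so the mark describes a pause and not an end.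

The forecast says 65% and 77.6%, and of the trend, it rises, holding that “each Z + L event uses two L because the tightly bound L.E locks up a second L”. Its Wednesday figure stands 1 percentage point below my mark.

The simulation gives 65.3% and 77.7%, and it rises, by 12 points, so the second view stands. At the end of Sunday's flask, Z.E holds 0.382% of the charged Z, and 1.0% of the L is still free.

Neither flask has come to rest. At ten times the time, Sunday's flask reaches 84.6% and Wednesday's 91.5%, while Z.E grows to 13.0% and 8.27% of the charged Z. In Sunday's flask, L.E falls from 0.127 M to 0.109 M over the same stretch. Sunday's long reading stands 20 points above its two-L mark of 64.8%, while Q in Sunday's flask moves from 44.9% to 51.7% of the charged Z. Wednesday's long reading still stands 6.9 points above Sunday's, so the long run gives neither the first chemist's 100 percent nor no change.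

With 0.099 M of X in Wednesday's flask, the two-L mark gives 92.8%. The simulation gives 88.7%, with 7.0% of the L still free.

The rate constants were chosen freely; what happens was integrated by code.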